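The constants used here are assumed; no experiment stands behind them.

Reciprocal molar is the unit of both equilibrium constants that make product from substrate and partner in this flask, so the two can be added.

substrate 5.0 mM; partner 3.50 mM (fed, over 1.5 s); precatalyst 0.25 mM; time 2.0 min; the fed solution adds 0.10 times the starting volume

    precatalyst → catalyst (k1 = 0.033 s⁻¹)
    substrate + partner ⇌ isomer of the product (K2 = 710 M⁻¹, k2 = 180 M⁻¹ s⁻¹)
    target + catalyst ⇌ isomer of the product + catalyst, rate k3*[catalyst]*[target] forward; the back reaction follows from the equilibrium constant (k3 = 300 M⁻¹ s⁻¹)
    substrate + partner ⇌ target (K4 = 290 M⁻¹, k4 = 920 M⁻¹ s⁻¹)

- why nothing more happens at 2.0 min, or that something still does (it is still moving / forward and back rates have come level / the partner has run out first / all of the substrate has reacted)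
- share of the substrate used up at 2.0 min
- target at 2.0 min, in percent of the substrate charged
- isomer of the product at 2.0 min, in percent of the substrate charged

- amounts are per litre of the starting volume; all of the dose is in the solution fed
- the reaction counts as stopped when no species that holds the substrate changes by six tenths of a point or more over the second half of the time
- run time (flask): 2.0 min

The first link is time. The addition that gives the isomer is the slower of the two direct ones. Its forward rate alone, with the whole partner counted at once, gives substrate a half-life of 1.1 s, far shorter than the 2.0 min of the run. So I reckon this flask at balance.

The second link divides each forward rate by its back rate, and time drops out. Call the constants K_t = 290 M⁻¹ for target and K_i = 710 M⁻¹ for isomer. Their sum is the summed binding constant, K_sum = 1000 M⁻¹. With x the target and isomer together, and c_substrate and c_partner here the totals in the flask: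

x = c_target + c_isomer = K_sum · (c_substrate − x) · (c_partner − x)

The third link puts in the charges as they stand:

x = 2.50 mM, conversion 50.0 %

That link is the weak one, since the charges are per starting volume and the feed adds 0.10 of that volume. Reforged, the flask holds 4.55 mM substrate and 3.18 mM partner in total:

x = 2.22 mM, conversion 48.9 %

The catalysed interchange carries the constant K_i/K_t, so the split at balance is the one the additions give, which is thermodynamic control. That makes my target 14.2 % and my isomer 34.7 %.

The forecast says forward and back rates have come level, with conversion 48.9 %, target 14.2 % and isomer 34.7 %, the same numbers as mine. It reads the catalyst the same way, “the catalyst only offering a further route between target and isomer”.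

The flask gives forward and back rates have come level, with conversion 48.9 %, target 14.2 % and isomer 34.7 %. In this flask substrate already stands at 51.1 % of its charge at 0.400 min. Now K_sum goes to the neighbour flask with 6.0 mM of partner, which is 5.45 mM after the feed:

x = 3.16 mM, conversion 69.5 %

That neighbour flask shows a conversion of 69.6 %, with 30.4 % substrate left at 2.00 min.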